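## Structural features

The target joins a trans-fused octalin (ring A: C1–C5 and C10, with the C3=C4 alkene and a C4 methyl; ring B: C5–C10) through one methylene, C11, to a cyclopent-2-enone (C1' carbonyl, C2' methoxy enol ether, C3' vinylic CH, C4' tertiary carbinol bearing the methyl ester, C5' CH bearing C11). Ring B carries four contiguous stereocentres: quaternary C5 (methyl), C10 (H), C9 (methyl) and quaternary C8 (methyl and C11). The C5 and C9 methyls are syn and 1,3-diaxial, the C8 methyl is anti to both, and C11 is equatorial and syn to the C9 methyl. C4' and C5' are adjacent on the five-membered ring, with the hydroxyl trans to C11. Fragile features are the β-hydroxy ketone C4'–C5'–C1' (elimination or retro-aldol in base), the epimerisable C5'–H, the acid-labile enol ether, and the C3=C4 alkene next to quaternary C5, which can migrate in strong acid. The real difficulty is twofold: the C9 methyl is in the less stable axial position and must be set kinetically and never equilibrated, and the neopentyl carbon C11 neither relays stereochemistry nor accepts SN2 alkylation. The key step exploits the cis relationship of the C9 methyl and C11 on the adjacent ring B carbons C9 and C8: they can be the carbonyl and acetal carbons of a γ-alkoxybutenolide fused at C8–C9, so ring B arises by [4+2] addition of a C7–C6–C5–C10 diene across the butenolide double bond, whose β-methyl becomes the C8 methyl.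

## Logic of the disconnections

The C4'–O bond of 34 is cut first, giving 33. C4' is α to the ester and γ to the enone, so the hydroxyl can come from the dienolate of 33 and an electrophilic oxygen source. The gain is an intermediate without the β-hydroxy ketone. The demand is attack at C4' (not C2'), anti to C11, with one equivalent of base so that C5' keeps its hydrogen.

The C3'–C4' bond of 33 is cut to give 32. A 4π electrocyclisation closes the five-membered ring with all its oxygenated carbons already in place. The demand is control of the sense of conrotation by an external chiral Lewis acid, because the decalin is insulated by C11; C5' then follows by protonation cis to the ester.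

The C4'=C5' double bond of 32 is cut to give 29 and 30. An aldol condensation brings in C4' and the ester as a two-carbon aldehyde. The demand is small: C5' is the only enolisable position of 29, and elimination should give the E alkene.

The C1'–C2' bond of 29 is cut to give 27 and 28. Acyl substitution of the N-methoxy-N-methylamide by metalated 28 delivers C2', C3' and the methoxy group in one operation. The demand is a single addition.

The C11–C5' bond of 27 is traced through the C11=C5' alkene of 26 to 24 and 25. C11 is neopentyl and cannot be alkylated, but as an aldehyde it olefinates. The demand is saturation of the disubstituted alkene without touching C3=C4.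

24 is taken back to 23 (C11 oxidation level), and the missing C2 oxygen is restored through 22 to 21. The C2 carbonyl is what allows ring A to be built and C10 to be set, and is removed through the dithioketal. The demand is that C3=C4 stays in place during desulfurisation.

The C3=C4 double bond of 21 is removed to give 19. It comes from dehydrogenation of the C2 ketone. The demand is enolisation toward C3, away from C1.

The C10–H bond of 19 is cut to give 18. Dissolving-metal reduction of the C1=C10 enone sets the trans ring fusion.

The C1=C10 double bond of 18 is cut to give 16. Intramolecular aldol condensation closes ring A. The demand is to avoid equilibrating C9, which is α to the C10 ketone from 13 to 17.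

The C4–C5 bond of 16 is cut to give 14 and 15. Conjugate addition of the regiodefined C5 enol ether to 15 makes the C5 quaternary centre. The demand is attack anti to the C9 methyl.

14 is traced through 13 and 12 to 11. These are adjustments of the C10 oxidation level and protection of the C11 hydroxyl.

The C9 methyl and the C11 hydroxymethyl of 11 are traced through 9 and 8 to the carbonyl and acetal carbons of 6. The two carbons are told apart by oxidation level: the aldehyde-level carbon is reduced first, and the carboxyl carbon is then taken down through lactol and hydrazone. The demand is that C9 is never epimerised.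

The C7–C8 and C9–C10 bonds of 6 are cut to give 3 and 5. This [4+2] disconnection removes ring B and three stereocentres at once. The demand is facial and regiochemical control on a slow, β,β-disubstituted dienophile.

3 comes from 1 and 2 by acetal exchange, and 5 from 4 by dienol silylation.

## Other disconnections considered

Alternative 1: The cut is C3'–C4' of the cyclopentenone. In the forward sense the dienone A2, activated by a chiral copper bis(oxazoline) Lewis acid bound to the ketone and methoxy oxygens, undergoes conrotatory 4π closure to the trans cyclopentenone A1. In its favour: it builds the five-membered ring with its full oxygen pattern in one catalytic step, the methoxy group fixes where the double bond ends up, and the donor and acceptor alkenes are matched in polarity. Against it as the organising disconnection: it simplifies only two stereocentres, one of which (C4') is planarised again in the last step, and leaves the five contiguous decalin centres and both quaternary carbons unaddressed. The catalyst must also impose its sense of rotation on a chiral substrate. Comparison: this closure and the chosen key step solve different halves of the molecule. For the five-membered ring the alternative is the better tool, and the chosen route adopts it as step 21 (A1 is 33, A2 is 32). On the decalin it offers nothing, and in step count it is neutral.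

Alternative 2: The cuts are C1–C2 and C5–C10, which remove rings A and B together. In the forward sense the trienone A4 (vinyl ketone tethered to a 2-silyloxydiene) cyclises intramolecularly, and base equilibration at C10 gives the trans-fused silyl enol ether A3. In its favour: two rings and the C5 quaternary centre form in one step, and the C4 enol ether should become the C4 methyl alkene in two operations (enol triflate, methyl coupling). Here the alternative is better than the chosen plan, which spends six steps on ring A. Against it: the diene terminus C5 is fully substituted with a methyl forced inside, which should make the cycloaddition sluggish. The only stereocentre present, C8, must be made enantioselectively beforehand and must control C5 across a flexible tether. The axial C9 methyl is not set at all and would have to come later from the C9 ketone. Comparison: the alternative is equal in how the trans fusion is reached (thermodynamic versus dissolving metal) and better in step economy. The chosen plan is better in stereochemical security, since C8 and C9 are set together by a rigid cis ring.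

Alternative 3: The cut is C8–C9. In the forward sense the silyl ketene acetal of the trans-fused δ-lactone A6 rearranges by a [3,3] shift through a boat transition state, contracting the lactone to the ring B acid A5. In its favour: C8 and C9 are created together with chirality transferred from C6, ring A and its alkene are already complete, and the side chain on C8 already contains C11 and C5'. On these points it is the equal or the better of the chosen plan. Against it: A6 needs three stereocentres (including quaternary C5) and a geometrically pure trisubstituted alkene before the key step. After it, the C9 carboxyl must be reduced to methyl and the C6=C7 alkene hydrogenated without touching C3=C4. Comparison: the alternative is shorter after its key step but longer before it, so overall step economy should be similar. The chosen plan starts from two small achiral pieces and a cheap auxiliary and sets the absolute configuration in the same step that builds the ring.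

Key step: step 3

Assumptions on the chemistry: C4 in 16–20 is carried as a mixture of epimers (left open in the SMILES) because it becomes sp2 in 21. 9 is an anomer mixture, and the carbinol centres of 17 and 31 are likewise open. 25, 28, 30 and the unnumbered reagents are taken as purchasable. The acetal epimer needed for the target enantiomer is 5S.

Step 1
Reactants: 1 5-hydroxy-4-methylfuran-2(5H)-one; 2 (−)-menthol
Product: 3 (5S)-5-[(1R,2S,5R)-menthyloxy]-4-methylfuran-2(5H)-one
Conditions: camphorsulfonic acid (cat.), toluene, reflux, Dean–Stark; 5S epimer separated by crystallisation or chromatography; the other epimer re-equilibrated under the same acid and recycled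
Reagents that add atoms: none
Why: Acid-catalysed acetal exchange of the cyclic hemiacetal with the alcohol; the acetal centre forms as a mixture but epimerises through the oxocarbenium ion under the same conditions, so the unwanted epimer is recyclable; this centre is the only source of absolute configuration for the decalin.

Step 2
Reactants: 4 (E)-2-methylbut-2-enal
Product: 5 (E)-1-(tert-butyldimethylsilyloxy)-2-methylbuta-1,3-diene
Conditions: TBSOTf, Et3N, Et2O, 0 °C to rt
Reagents that add atoms: tert-butyldimethylsilyl trifluoromethanesulfonate, CC(C)(C)[Si](C)(C)OS(=O)(=O)C(F)(F)F
Why: Soft enolisation (O-silylation, then γ-deprotonation) gives the silyl dienol ether; the 1E isomer should predominate, and any 1Z isomer cannot reach the s-cis conformation and is a spectator in step 3.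

Step 3
Reactants: 3 (5S)-5-menthyloxy-4-methylfuran-2(5H)-one; 5 (E)-1-(tert-butyldimethylsilyloxy)-2-methylbuta-1,3-diene
Product: 6 cis-fused ring B butenolide adduct (8-methyl, 10-OTBS, C5=C6; lactone carbonyl on C9, menthyloxy acetal carbon C11 on C8)
Conditions: 5 (3 equiv), BHT (cat.), toluene, 120 °C, sealed tube (or 13 kbar, CH2Cl2, rt)
Reagents that add atoms: none
Why: Concerted, asynchronous, normal-electron-demand [4+2] cycloaddition between the diene HOMO and the butenolide LUMO; the closest known reaction type is the thermal Diels–Alder addition of 1-silyloxybutadienes to 5-alkoxyfuran-2(5H)-ones. Ring B is the only ring closed, by suprafacial–suprafacial [4+2] ring formation that makes both C7–C8 and C9–C10 in one step, while the lactone ring is carried through intact. Regiochemistry follows polarisation: the unsubstituted diene terminus (largest HOMO coefficient, future C7) bonds to the butenolide β-carbon (C8) and the oxygen-bearing terminus (C10) to the α-carbon (C9). C8 is controlled by the acetal centre of 3, because the diene approaches the face opposite the menthyloxy group. C9 follows from C8 because the dienophile double bond is held cis in the five-membered ring, which puts the lactone carbonyl carbon (future C9 methyl) and the acetal carbon (future C11) on the same face. C10 is set by the endo transition state (silyloxy cis to the lactone carbonyl) and does not matter, since C10 becomes a ketone in step 8. The selectivities needed are facial and regiochemical, secured by the acetal substituent and the 1-silyloxy donor. The β-methyl group makes the dienophile slow, hence excess diene, heat in a sealed vessel or high pressure, and a radical inhibitor.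

Step 4
Reactants: 6 cis-fused ring B butenolide adduct
Product: 8 cis-fused 10-hydroxy γ-lactone (carbonyl on C9; ring OCH2 is C11), via seco hydroxy acid 7 (not isolated)
Conditions: NaOH, NaBH4, MeOH–THF–H2O, 0 °C to rt; then 2 M HCl to pH 1, rt
Reagents that add atoms: none
Why: Saponification of the pseudo-ester frees the C9 carboxylate and the non-enolisable C11 aldehyde (menthol is lost), NaBH4 reduces only the aldehyde, and acidification relactonises the cis hydroxy acid and hydrolyses the allylic silyl ether. The two carbons are thus told apart by oxidation level while C9 stays locked by the cis ring fusion.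

Step 5
Reactants: 8 cis-fused 10-hydroxy γ-lactone
Product: 9 lactol (C9–CH(OH)–O–C11H2, anomer mixture)
Conditions: i-Bu2AlH (2.5 equiv), CH2Cl2, −78 °C; aq. potassium sodium tartrate
Reagents that add atoms: none
Why: Partial reduction of a γ-lactone to the lactol; the tetrahedral aluminate survives at low temperature until work-up, and the extra hydride is consumed by the free C10 hydroxyl.

Step 6
Reactants: 9 lactol
Product: 11 5-(hydroxymethyl)-2,5,6-trimethylcyclohex-2-en-1-ol (C10 hydroxyl, C9 methyl and C11 all on one face), via tosylhydrazone 10 (not isolated)
Conditions: TsNHNH2, MeOH, 50 °C; then catecholborane, CHCl3, 0 °C to rt; then NaOAc·3H2O, reflux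
Reagents that add atoms: none
Why: The lactol reacts through its hydroxy aldehyde form to give the tosylhydrazone, which is reduced by hydride addition and loss of sulfinate and N2 (Caglioti-type reduction) to the C9 methyl. The near-neutral conditions avoid the C9 epimerisation and retro-aldol cleavage of the β-hydroxy aldehyde that hot alkali would invite.

Step 7
Reactants: 11 diol
Product: 12 primary (C11) tert-butyldimethylsilyl ether of 11
Conditions: TBSCl (1.05 equiv), imidazole, CH2Cl2, 0 °C
Reagents that add atoms: tert-butyldimethylsilyl chloride, CC(C)(C)[Si](C)(C)Cl
Why: Silylation distinguishes the primary neopentyl alcohol from the hindered secondary allylic alcohol flanked by C9 and the C5 methyl; the ether stops the C11 oxygen adding to the C10 ketone in later steps.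

Step 8
Reactants: 12 mono-silyl ether
Product: 13 5-[(tert-butyldimethylsilyloxy)methyl]-2,5,6-trimethylcyclohex-2-en-1-one (C10 ketone conjugated with C5=C6)
Conditions: DMP (1,1,1-triacetoxy-1,1-dihydro-1,2-benziodoxol-3(1H)-one), NaHCO3, CH2Cl2, 0 °C to rt
Reagents that add atoms: none
Why: Buffered periodinane oxidation of the allylic alcohol to the enone is neutral, so the α-stereocentre C9 is not enolised.

Step 9
Reactants: 13 enone
Product: 14 triethylsilyl enol ether (C10(OSiEt3)=C5, C6 saturated)
Conditions: Et3SiH, RhCl(PPh3)3 (2 mol %), toluene, 60 °C
Reagents that add atoms: triethylsilane, CC[SiH](CC)CC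
Why: Rhodium-catalysed 1,4-hydrosilylation of an enone with a monohydrosilane gives the silyl enol ether on the former enone carbons only. The C5 nucleophile is thus regiodefined without any base that could move the double bond toward C9 or epimerise it.

Step 10
Reactants: 14 triethylsilyl enol ether; 15 (E)-pent-3-en-2-one
Product: 16 1,5-diketone (C5 quaternary: methyl and the 4-oxopentan-2-yl chain; C10 ketone)
Conditions: TiCl4 (1.1 equiv), CH2Cl2, −78 °C; then H2O
Reagents that add atoms: none
Why: Mukaiyama–Michael addition, a reaction that tolerates formation of a quaternary carbon next to a tertiary one. The C9 methyl sits pseudoaxial to avoid the silyloxy group, so the enone should add to C5 from the opposite face, leaving the C5 methyl syn to the C9 methyl as required; C4 is formed without control and is erased later.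

Step 11
Reactants: 16 1,5-diketone
Product: 18 octalone (C2 ketone; C1=C10 alkene), via ketol 17 (not isolated)
Conditions: LiN(i-Pr)2 (1.1 equiv), THF, −78 to −20 °C; then MsCl, Et3N, DMAP (cat.), −20 °C to rt
Reagents that add atoms: none
Why: Kinetic deprotonation takes the accessible methyl-ketone CH3 rather than the hindered C9–H, and the enolate closes ring A by 6-(enolexo)-exo-trig aldol addition to the C10 ketone. Mesylation of the tertiary alkoxide and E1cB loss through the C1 enolate give the conjugated enone without the equilibrating base of a classical Robinson annulation.

Step 12
Reactants: 18 octalone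
Product: 19 trans-fused decal-2-one (C10–H anti to the C5 methyl)
Conditions: Li, NH3(l)–THF, t-BuOH (1 equiv), −78 °C; then NH4Cl
Reagents that add atoms: none
Why: Dissolving-metal reduction of the enone; the β-carbanion at C10 is protonated axially, anti to the angular C5 methyl, giving the trans fusion, and C9 (γ to the carbonyl) is not deprotonated under these conditions.

Step 13
Reactants: 19 trans-decalone
Product: 21 enone (C2 ketone; C3=C4 alkene bearing the C4 methyl), via trimethylsilyl enol ether 20 (not isolated)
Conditions: LiN(i-Pr)2, Me3SiCl, THF, −78 °C; then Pd(OAc)2 (1.1 equiv), MeCN, rt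
Reagents that add atoms: none
Why: Kinetic enolisation of a trans-fused 2-decalone goes away from the ring fusion (toward C3), and Saegusa–Ito oxidation of that silyl enol ether gives the C3=C4 enone. Both C4 epimers converge here.

Step 14
Reactants: 21 enone
Product: 22 C2 1,3-dithiolane with free C11 hydroxyl
Conditions: HS(CH2)2SH, BF3·OEt2 (3 equiv), CH2Cl2, 0 °C to rt
Reagents that add atoms: ethane-1,2-dithiol, SCCS
Why: Lewis-acid thioketalisation of a β,β-disubstituted enone occurs at the carbonyl without conjugate addition or alkene migration, and excess BF3·OEt2 also cleaves the primary silyl ether, which is needed off for step 16.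

Step 15
Reactants: 22 hydroxy dithiolane
Product: 23 decalin alcohol (C11–OH; C3=C4 alkene, C2 now CH2)
Conditions: Raney Ni (W-2), EtOH, reflux
Reagents that add atoms: none
Why: Reductive desulfurisation replaces both C–S bonds by C–H, and the hindered trisubstituted alkene next to quaternary C5 is expected to survive, as in the classical conversion of enone dithioketals to alkenes.

Step 16
Reactants: 23 decalin alcohol
Product: 24 C11 aldehyde
Conditions: DMP, NaHCO3, CH2Cl2, rt
Reagents that add atoms: none
Why: Neutral oxidation of the neopentyl alcohol; the aldehyde has no α-hydrogen and cannot epimerise or enolise.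

Step 17
Reactants: 24 C11 aldehyde; 25 diethyl [2-(methoxy(methyl)amino)-2-oxoethyl]phosphonate
Product: 26 (E)-N-methoxy-N-methyl enamide (C11=C5')
Conditions: NaH, THF, 0 to 50 °C
Reagents that add atoms: none
Why: Horner–Wadsworth–Emmons olefination is the reliable way to form a C–C bond at the neopentyl carbon, since a hindered aldehyde still olefinates where SN2 alkylation would fail.

Step 18
Reactants: 26 unsaturated amide
Product: 27 saturated N-methoxy-N-methylamide (C11H2–C5'H2)
Conditions: 2-nitrobenzenesulfonohydrazide, Et3N, CH2Cl2, rt
Reagents that add atoms: none
Why: Diimide generated in situ transfers H2 concertedly to the disubstituted alkene and leaves the hindered trisubstituted C3=C4 alkene and the N–O bond untouched.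

Step 19
Reactants: 27 saturated amide; 28 methyl vinyl ether
Product: 29 2-methoxy enone (C1' ketone, C2'(OMe)=C3'H2, C5'H2)
Conditions: 28, t-BuLi, THF, −78 to 0 °C; then 27, −78 °C; aq. NH4Cl
Reagents that add atoms: none
Why: α-Lithiated methyl vinyl ether adds once to the N-methoxy-N-methylamide because the chelated tetrahedral intermediate survives until work-up, giving the ketone with C2', C3' and the methoxy group in place.

Step 20
Reactants: 29 2-methoxy enone; 30 methyl glyoxylate
Product: 32 (E)-dienone (MeO2C–C4'H=C5'(C11)–C1'(=O)–C2'(OMe)=C3'H2), via aldol adduct 31 (not isolated)
Conditions: LiN(SiMe3)2, THF, −78 °C; 30; then MsCl, Et3N, −78 to 0 °C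
Reagents that add atoms: none
Why: C5' is the only enolisable position of 29; aldol addition to the glyoxylate and E1cB elimination of the mesylate give the enedione-type alkene, expected as the E isomer with the ester trans to the ketone.

Step 21
Reactants: 32 dienone
Product: 33 trans-4-carbomethoxy-2-methoxy-5-(decalinylmethyl)cyclopent-2-enone
Conditions: Cu(OTf)2 (10 mol %), t-Bu-bis(oxazoline) (11 mol %; the ligand antipode, whichever gives 33, is fixed by a trial run), 4 Å MS, CH2Cl2, 0 °C to rt
Reagents that add atoms: none
Why: Nazarov cyclisation: divalent copper chelated by the ketone and methoxy oxygens generates the pentadienyl cation, conrotatory 4π closure forms C3'–C4', the methoxy group localises the oxyallyl cation so that proton loss from C3' gives the enol ether, and the enolate is protonated at C5' cis to the C4' ester. The chiral ligand is expected to dictate the sense of conrotation, and through it C5', because the decalin is insulated by C11.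

Step 22
Reactants: 33 cyclopentenone
Product: 34 dysidenone B
Conditions: KN(SiMe3)2 (1.05 equiv), THF, −78 °C; 2-(phenylsulfonyl)-3-phenyloxaziridine, −78 °C; AcOH
Reagents that add atoms: 2-(phenylsulfonyl)-3-phenyloxaziridine, O=S(=O)(c1ccccc1)N1OC1c1ccccc1
Why: The most acidic proton (C4', α to the ester and γ to the enone) is removed to give the extended enolate, and electrophilic oxygen transfer from the N-sulfonyloxaziridine at C4', anti to the C5' side chain, gives the tertiary alcohol trans to C11. One equivalent of base at low temperature leaves C5'–H untouched, and the acidic quench prevents elimination of the β-hydroxy ketone.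

## Compound list

1 | 5-hydroxy-4-methylfuran-2(5H)-one | CC1=CC(=O)OC1O | starting material
2 | (−)-menthol, (1R,2S,5R)-2-isopropyl-5-methylcyclohexanol | CC(C)[C@@H]1CC[C@@H](C)C[C@H]1O | starting material
3 | (5S)-5-[(1R,2S,5R)-menthyloxy]-4-methylfuran-2(5H)-one | CC1=CC(=O)O[C@@H]1O[C@@H]1C[C@H](C)CC[C@H]1C(C)C | intermediate
4 | (E)-2-methylbut-2-enal | C/C=C(\C)C=O | starting material
5 | (E)-1-(tert-butyldimethylsilyloxy)-2-methylbuta-1,3-diene | C=C/C(C)=C/O[Si](C)(C)C(C)(C)C | intermediate
6 | cis-fused ring B butenolide adduct (8-methyl, 10-OTBS cis to the lactone carbonyl, C5=C6, menthyloxy anti to ring B) | C[C@]12CC=C(C)[C@@H](O[Si](C)(C)C(C)(C)C)[C@H]1C(=O)O[C@@H]2O[C@@H]1C[C@H](C)CC[C@H]1C(C)C | intermediate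
7 | seco hydroxy acid (C9 carboxylic acid, C11 hydroxymethyl, 10-OTBS) | OC[C@@]1(C)CC=C(C)[C@@H](O[Si](C)(C)C(C)(C)C)[C@H]1C(=O)O | intermediate
8 | cis-fused 10-hydroxy γ-lactone (carbonyl on C9, ring OCH2 = C11) | C[C@]12CC=C(C)[C@@H](O)[C@H]1C(=O)OC2 | intermediate
9 | lactol of 8 (anomer mixture) | C[C@]12CC=C(C)[C@@H](O)[C@H]1C(O)OC2 | intermediate
10 | tosylhydrazone of the ring-opened hydroxy aldehyde | OC[C@@]1(C)CC=C(C)[C@@H](O)[C@H]1/C=N/NS(=O)(=O)c1ccc(C)cc1 | intermediate
11 | 5-(hydroxymethyl)-2,5,6-trimethylcyclohex-2-en-1-ol (10-OH, 9-methyl and C11 cis) | OC[C@@]1(C)CC=C(C)[C@@H](O)[C@H]1C | intermediate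
12 | C11 tert-butyldimethylsilyl ether of 11 | CC(C)(C)[Si](C)(C)OC[C@@]1(C)CC=C(C)[C@@H](O)[C@H]1C | intermediate
13 | 5-[(tert-butyldimethylsilyloxy)methyl]-2,5,6-trimethylcyclohex-2-en-1-one | CC(C)(C)[Si](C)(C)OC[C@@]1(C)CC=C(C)C(=O)[C@H]1C | intermediate
14 | triethylsilyl enol ether (C10(OSiEt3)=C5) | CC(C)(C)[Si](C)(C)OC[C@@]1(C)CCC(C)=C(O[Si](CC)(CC)CC)[C@H]1C | intermediate
15 | (E)-pent-3-en-2-one | C/C=C/C(C)=O | starting material
16 | 1,5-diketone (C5 quaternary, C4 epimers) | CC(C)(C)[Si](C)(C)OC[C@@]1(C)CC[C@](C)(C(C)CC(C)=O)C(=O)[C@H]1C | intermediate
17 | ketol (10-hydroxy decal-2-one, C4 and C10 open) | CC(C)(C)[Si](C)(C)OC[C@@]1(C)CC[C@]2(C)C(C)CC(=O)CC2(O)[C@H]1C | intermediate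
18 | octalone (C2 ketone, C1=C10) | CC(C)(C)[Si](C)(C)OC[C@@]1(C)CC[C@]2(C)C(C)CC(=O)C=C2[C@H]1C | intermediate
19 | trans-fused decal-2-one | CC(C)(C)[Si](C)(C)OC[C@@]1(C)CC[C@]2(C)C(C)CC(=O)C[C@H]2[C@H]1C | intermediate
20 | trimethylsilyl enol ether (C2(OSiMe3)=C3) | CC(C)(C)[Si](C)(C)OC[C@@]1(C)CC[C@]2(C)C(C)C=C(O[Si](C)(C)C)C[C@H]2[C@H]1C | intermediate
21 | enone (C2 ketone, C3=C4) | CC(C)(C)[Si](C)(C)OC[C@@]1(C)CC[C@]2(C)C(C)=CC(=O)C[C@H]2[C@H]1C | intermediate
22 | C2 1,3-dithiolane, C11 alcohol | OC[C@@]1(C)CC[C@]2(C)C(C)=CC3(SCCS3)C[C@H]2[C@H]1C | intermediate
23 | decalin alcohol (C11–OH) | OC[C@@]1(C)CC[C@]2(C)C(C)=CCC[C@H]2[C@H]1C | intermediate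
24 | C11 aldehyde | O=C[C@@]1(C)CC[C@]2(C)C(C)=CCC[C@H]2[C@H]1C | intermediate
25 | diethyl [2-(methoxy(methyl)amino)-2-oxoethyl]phosphonate | CCOP(=O)(CC(=O)N(C)OC)OCC | starting material
26 | (E)-N-methoxy-N-methyl enamide (C11=C5') | CON(C)C(=O)/C=C/[C@@]1(C)CC[C@]2(C)C(C)=CCC[C@H]2[C@H]1C | intermediate
27 | saturated N-methoxy-N-methylamide | CON(C)C(=O)CC[C@@]1(C)CC[C@]2(C)C(C)=CCC[C@H]2[C@H]1C | intermediate
28 | methyl vinyl ether | COC=C | starting material
29 | 2-methoxy enone (C1' ketone) | COC(=C)C(=O)CC[C@@]1(C)CC[C@]2(C)C(C)=CCC[C@H]2[C@H]1C | intermediate
30 | methyl glyoxylate | COC(=O)C=O | starting material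
31 | aldol adduct (C4' carbinol, C4' and C5' open) | COC(=O)C(O)C(C[C@@]1(C)CC[C@]2(C)C(C)=CCC[C@H]2[C@H]1C)C(=O)C(=C)OC | intermediate
32 | (E)-dienone | COC(=O)/C=C(/C(=O)C(=C)OC)C[C@@]1(C)CC[C@]2(C)C(C)=CCC[C@H]2[C@H]1C | intermediate
33 | trans-4-carbomethoxy-2-methoxy-5-(decalinylmethyl)cyclopent-2-enone | COC(=O)[C@@H]1C=C(OC)C(=O)[C@H]1C[C@@]1(C)CC[C@]2(C)C(C)=CCC[C@H]2[C@H]1C | intermediate
34 | dysidenone B | COC(=O)[C@@]1(O)C=C(OC)C(=O)[C@H]1C[C@@]1(C)CC[C@]2(C)C(C)=CCC[C@H]2[C@H]1C | target

## Step count and least certain steps

Total: 22 steps. Longest linear sequence: 21 steps (steps 1 and 3–22, from 1); step 2 is a one-step branch.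

Step 3 (key step). The most likely failure is a cycloaddition too slow for the diene to survive (polymerisation, desilylation or cycloreversion at the temperature needed), because the dienophile creates a quaternary carbon. Facial selectivity could also erode at high temperature. Fallback: replace the chiral dienophile by the far more reactive citraconic anhydride and resolve. Setting out from 5, cycloaddition with citraconic anhydride near room temperature should give the racemic cis anhydride adduct F1 with the same regiochemistry. NaBH4 attacks the carbonyl next to the quaternary carbon and gives the racemic silyloxy lactone F2. Acidic methanol removes the silyl group to give 8 together with its enantiomer F3. Lipase-mediated acetylation with vinyl acetate then separates the enantiomers, as free alcohol and as the acetate F4 (drawn for the unwanted enantiomer; if the enzyme prefers the wanted one, its acetate is methanolysed). The route is rejoined at 8.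

Step 10. The C–C bond must form at a tetrasubstituted enol ether carbon next to the quaternary C8 side of the ring. The likely failures are silyl transfer or protodesilylation without addition, and insufficient facial discrimination at C5. Fallback: anionic conjugate addition to an α-silyl enone, which is a better acceptor for hindered enolates. Setting out from 14, MeLi should release the regiodefined lithium enolate, which adds to (E)-3-(trimethylsilyl)pent-3-en-2-one to give the α-silyl diketone F5. KF in MeOH removes the silyl group, and the route is rejoined at 16.

Step 11. The aldol addition to the very hindered C10 ketone may revert before the alkoxide is trapped, elimination may go toward C9 instead of C1, and any forcing would start to equilibrate C9. Fallback: make the ring closure an irreversible olefination. Setting out from 14, the same Lewis-acid Michael addition to dimethyl [(E)-2-oxopent-3-en-1-yl]phosphonate should give the keto phosphonate F6. Intramolecular Horner–Wadsworth–Emmons reaction (LiCl, DBU, MeCN) then gives the enone directly, and the route is rejoined at 18.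

Step 21. The catalyst may not control the sense of conrotation on this substrate, giving a mixture at C4' and C5'. Isomerisation of the enoate or hydrolysis of the enol ether could also compete. Fallback: give up asymmetric induction and separate. Setting out from 32, cyclisation with achiral Sc(OTf)3 should give 33 together with its ring diastereomer F7. The two are diastereomers because of the decalin and are separable by chromatography, and the route is rejoined at 33.

Step 22. Oxygen may be transferred to C2' instead of C4', excess base may deprotonate C5' and scramble it, and the product alkoxide may eliminate or add to the sulfonimine. Fallback: electrophilic halogenation followed by solvolysis. Setting out from 33, NBS with catalytic Et3N should brominate the dienol at C4' to give the tertiary bromide F8. AgOTf in aqueous acetone with 2,6-lutidine then replaces bromide by water, which is expected to enter anti to the C5' side chain, and the route is rejoined at 34.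

## Further compounds

F1 | step 3 | racemic cis anhydride adduct of 5 with citraconic anhydride (one enantiomer drawn) | C[C@]12CC=C(C)[C@@H](O[Si](C)(C)C(C)(C)C)[C@H]1C(=O)OC2=O
F2 | step 3 | racemic 10-silyloxy γ-lactone (one enantiomer drawn) | C[C@]12CC=C(C)[C@@H](O[Si](C)(C)C(C)(C)C)[C@H]1C(=O)OC2
F3 | step 3 | enantiomer of 8 | C[C@@]12CC=C(C)[C@H](O)[C@@H]1C(=O)OC2
F4 | step 3 | C10 acetate of the enantiomer of 8 | C[C@@]12CC=C(C)[C@H](OC(C)=O)[C@@H]1C(=O)OC2
F5 | step 10 | α-trimethylsilyl 1,5-diketone | CC(C)(C)[Si](C)(C)OC[C@@]1(C)CC[C@](C)(C(C)C(C(C)=O)[Si](C)(C)C)C(=O)[C@H]1C
F6 | step 11 | keto phosphonate | CC(C)(C)[Si](C)(C)OC[C@@]1(C)CC[C@](C)(C(C)CC(=O)CP(=O)(OC)OC)C(=O)[C@H]1C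
F7 | step 21 | C4',C5' ring diastereomer of 33 | COC(=O)[C@H]1C=C(OC)C(=O)[C@@H]1C[C@@]1(C)CC[C@]2(C)C(C)=CCC[C@H]2[C@H]1C
F8 | step 22 | C4' bromide of 33 (C4' epimers) | COC(=O)C1(Br)C=C(OC)C(=O)[C@H]1C[C@@]1(C)CC[C@]2(C)C(C)=CCC[C@H]2[C@H]1C
A1 | alternative 1 | trans-4-carbomethoxy-2-methoxy-5-alkylcyclopent-2-enone (same as 33) | COC(=O)[C@@H]1C=C(OC)C(=O)[C@H]1C[C@@]1(C)CC[C@]2(C)C(C)=CCC[C@H]2[C@H]1C
A2 | alternative 1 | 2-methoxy dienone (same as 32) | COC(=O)/C=C(/C(=O)C(=C)OC)C[C@@]1(C)CC[C@]2(C)C(C)=CCC[C@H]2[C@H]1C
A3 | alternative 2 | trans-decalone silyl enol ether | C=CC[C@@]1(C)CC[C@]2(C)C(O[Si](C)(C)C(C)(C)C)=CCC[C@H]2C1=O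
A4 | alternative 2 | trienone with vinyl ketone and 2-silyloxydiene | C=CC[C@@](C)(CC/C(C)=C(\O[Si](C)(C)C(C)(C)C)C=C)C(=O)C=C
A5 | alternative 3 | ring B cyclohexene C9 carboxylic acid | OC(=O)[C@@H]1[C@@H]2CCC=C(C)[C@@]2(C)C=C[C@]1(C)CCO[Si](C)(C)C(C)(C)C
A6 | alternative 3 | trans-fused δ-lactone with (E)-alkenyl group on C6 | O=C1C[C@@H]2CCC=C(C)[C@@]2(C)[C@H](O1)/C=C(\C)CCO[Si](C)(C)C(C)(C)C
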